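## Analysis of the target

- The target is a halogenated cuparane-type sesquiterpenoid in which a cyclopentane (C1' quaternary methyl carbon, C2' gem-dimethyl, C3' CHBr, C4' CH2, C5' CHOH) is joined through the single bond C1'–C1 to a cyclohexane (C1 tertiary carbinol, C4 CMeCl, C5 CHBr).
- Three fully substituted carbons stand in a row (C2', C1', C1), so every bond made to C1 is made next to a quaternary centre.
- On the cyclopentane (C1' S, C3' S, C5' R) the C3' bromine, the C5' hydroxyl and the C1 substituent share one face and the C1' methyl group takes the other.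
- On the cyclohexane (C1 R, C4 S, C5 S) the C1 hydroxyl and the C4 chlorine are cis and the C5 bromine is trans to both. In the chair that keeps the cyclopentyl group equatorial the two halogens are therefore trans-diequatorial, which diaxial anti addition of bromine and chloride to a C4=C5 alkene would not give.
- Sensitive elements are the tertiary chloride next to a secondary bromide (ionisation, loss of HX), the neopentyl C3' bromide (hard to make by substitution, and lost by β-elimination if C5' were ever a carbonyl), and the 1,3-diol C5'–C1'–C1 (retro-aldol or fragmentation).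
- The synthesis is hard because the cyclohexane configuration must be related to that of the cyclopentane across the rotating C1'–C1 bond, and because the C1'/C3'/C5' triad must be built around a quaternary carbon.
- The strategy rests on one feature: at C1' the carbinol carbon C1 is cis to the C5' oxygen. That is the relationship frozen in a cis-fused cyclopentane β-lactone (6-oxabicyclo[3.2.0]heptan-7-one) whose acyl carbon is C1 and whose ring oxygen is the C5' oxygen.

## Retrosynthetic reasoning

**C4–Cl (31 to 30).** The C4–Cl bond is cut and C4 is reconnected to the C1 oxygen, giving bridged ether 30. Chlorine is cis to the C1 hydroxyl and trans to the C5 bromine, so the C1 oxygen can hold the place of chlorine on the correct face. The forward step has to ionise C4–O, not C1–O, and return chloride with retention. The antiperiplanar C5 bromine and a Lewis acid that carries its own chloride and is anchored on the free C5' hydroxyl should provide this.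

**C3'–Br and the C5' protecting group (30 to 29 to 27).** The C3' bromide is traced to a C3' boronate of opposite configuration, because a bromide cannot survive at C3' while C5' is a carbonyl and cannot be made by substitution at a neopentyl carbon with a carbon-based leaving group. The exchange is placed at 27, where the alkene has been consumed and both oxygens are masked, so the aryllithium that activates boron meets no acidic hydrogen and the electrophilic bromine meets no alkene.

**C5–Br and C4–O (27 to 26, then 26 to 25).** Both bonds are cut together to reveal the C4=C5 alkene and the free C1 hydroxyl of 26. Transannular bromoetherification transfers the C1 configuration to C4 and C5 in one step, because only the bromonium ion anti to the hydroxyl can be captured. The silyl ether on C5' in 26 keeps the second hydroxyl out of this step and out of the boron exchange; it comes from diol 25.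

**C4=C5 (25 to 24).** The ring alkene is cut to the two terminal alkenes of 24. Ring-closing metathesis is neutral, tolerates the boronate and the diol, and places the trisubstituted alkene exactly where the halogens are needed.

**C1–C6 and C1–C2 (24 to 22 and 23; 22 to 19 and 20; 19 to 18).** C1 becomes stereogenic only because C2 and C6 carry different alkenes, so its configuration is decided by the order in which the two chains are added to the acyl carbon. The C2 chain (from 20 through 21) is added first to N-methoxy-N-methylamide 19. Allyl reagent 23 is then added to ketone 22 under chelation with the C5' oxygen, on the face of the C1' methyl group. Amide 19 comes from lactone 18 by acyl–oxygen cleavage, the strain of 18 making up for the hindrance at C1.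

**C1'–C5' and O–C1 (18 to 15).** This is the key disconnection. Both ring bonds of the β-lactone are cut to give aldehyde acid 15. In the forward direction an ammonium enolate at C1' adds to the C5' aldehyde and the alkoxide lactonises. This forms the cyclopentane, the quaternary centre and the C5' oxygen in one operation, and the cis fusion guarantees that C1 and the C5' oxygen share a face. The C1' centre of 15 need not be controlled, since it is planar in the enolate.

**C3'–B and end-group differentiation (15 to 14 to 13 to 11 and 12).** The acid is masked as a benzyl ester and the aldehyde as an N-methoxy-N-methylamide, so the two termini are distinguished from the start. The C3'–B bond is cut to E-enamide 11 and diboron 12; catalytic conjugate borylation sets the only stereocentre that the key step must read.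

**C3'=C4' and C1'–C2' (11 to 9 and 10; 9 to 7 to 6 to 3 to 1 and 2).** The enamide is cut at the alkene to aldehyde 9 and phosphonate 10. Aldehyde 9 comes from terminal alkene 7 by cleavage of the C=C bond. The bond between the two adjacent substituted carbons C1' and C2' is cut by a [3,3] disconnection of acid 6 to prenyl ester 3, made from 1 and 2. A sigmatropic shift is the most dependable way to join a tertiary to a quaternary carbon.

## Alternatives that were turned down

**Alternative 1:** The cyclopentane would be taken from (1R,3S)-camphoric acid A3, whose C1 carboxyl becomes C1 of the cyclohexane. The halogens are disconnected as here, through cyclohexenol A2 and bridged bromo ether A1 (the same compound as 30).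
- Forward key step: an electrophilic bromine source forms the bromonium ion of the C4=C5 alkene of A2 anti to the C1 hydroxyl, which attacks C4 across the ring to give A1.
- For it: A3 is cheap and enantiopure and already holds the quaternary C1' in the right absolute configuration with the correct carbon at C1. No catalyst has to be matched to a substrate, so on absolute stereocontrol and on the first steps it is stronger than the chosen route. Its bromoetherification is as dependable as step 15 here.
- Against it: A3 has a plain methylene at C5' and a carboxyl at C3'. An oxygen would have to be put on an unactivated carbon next to the quaternary centre and cis to the C1' carboxyl. The C3' carboxyl would have to be replaced by bromine with retention on a neopentyl carbon, where a radical decarboxylative bromination is expected to deliver bromine to the less hindered face, trans to C1. The two carboxyls must also be told apart.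
- Comparison: these are several uncertain steps at exactly the positions that the chosen key step functionalises directly. There the C5' oxygen and C1' arise together, and C3' arrives as a boronate that can be exchanged with inversion.

**Alternative 2:** Three bonds are cut at once (C1'–C2', C3'–Br and C1–O), leading from the cyclic carbonate A4 back to the acyclic diene tert-butyl carbonate A5.
- Forward key step: a strongly electrophilic bromosulfonium-type bromine donor forms the bromonium ion of the prenyl alkene of A5. The tetrasubstituted C1'=C1 alkene attacks C2' to close the cyclopentane, and the carbonate carbonyl traps the C1 cation with loss of isobutene to give A4.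
- For it: the neopentyl C3' bromide is installed directly during ring formation, with no boron detour and no invertive exchange. On that point, and in steps to the bicyclic core, it is stronger than the chosen route.
- Against it: the C2' cation can be attacked by either end of the tetrasubstituted alkene, and closure through C1 would give a six-membered ring with an equally tertiary cation, so ring size is not secured. The configuration of C1' and of C3' relative to C5' is only filtered by the carbonate capture, not enforced. The cyclohexane of A4 is a symmetrical ketal, so C1 is not yet stereogenic. Its configuration would later depend on which of two diastereotopic α-carbons of the C4 ketone becomes C5, a choice made four bonds from the nearest stereocentre. The C4 methyl group, the alkene and the bromoether relay would still have to follow.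
- Comparison: the chosen route fixes ring size and the C1/C5'-oxygen relationship by the geometry of a four-membered ring, and sets C1 by addition to a ketone directly attached to the stereodefined C1'.

**Alternative 3:** The C1–O bond is cut last. Both cyclohexane halogens are placed by ordinary diaxial anti addition on a ring that still lacks the C1 oxygen, and the oxygen is then delivered from C5': iminocarbonate A6 is traced to the tertiary C1 bromide A7 bearing a C5' N-trifluoroethylcarbamate.
- Forward key step: a halophilic silver salt ionises the C1 bromide of A7 and the carbamate carbonyl oxygen closes the six-membered iminocarbonate A6.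
- For it: it uses the kinetically natural dihalogenation in one step, without an ether relay, and it avoids two organometallic additions to a hindered acyl carbon. On the number of steps spent on the halogens it is stronger.
- Against it: the C1 cation sits next to the quaternary C1' and is set up for a 1,2-shift. The tether is attached through the rotating C1'–C1 bond and can reach either face of the planar cation, so the C1 configuration rests on a weak axial or equatorial preference. The silver salt also meets a tertiary chloride at C4 with an anti bromine that can ionise as well. The tertiary bromide itself must come from a selective C–H bromination.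
- Comparison: the chosen route pays for the relay with extra steps, but each stereocentre of the cyclohexane is set by an intramolecular or chelate-controlled event.

Key step: step 9

Assumption: the sense of induction of the copper–Josiphos catalyst (step 6) and of the isothiourea (step 9) on these substrates is assigned by analogy with simpler cases; both catalysts exist in either enantiomeric form, and the mirror-image catalyst is used wherever the analogy does not hold.

Abbreviation: pinacolboryl = 4,4,5,5-tetramethyl-1,3,2-dioxaborolan-2-yl.

## Route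

Step 1
Reactants: 1 3-methylbut-2-en-1-ol; 2 propanoyl chloride
Product: 3 3-methylbut-2-en-1-yl propanoate
Conditions: Et3N, DMAP (cat.), CH2Cl2, 0 °C → rt
Reagents that add atoms: none
Why: Acylation of a primary allylic alcohol by an acid chloride (nucleophilic acyl substitution); no stereocentre is formed.

Step 2
Reactants: 3 3-methylbut-2-en-1-yl propanoate
Product: 6 rac-2,3,3-trimethylpent-4-enoic acid, via silyl ketene acetal 4 (not isolated), via trimethylsilyl ester 5 (not isolated)
Conditions: LiN(iPr)2, THF, −78 °C; Me3SiCl; −78 → 65 °C; then 1 M HCl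
Reagents that add atoms: none
Why: Ireland–Claisen rearrangement: O-silylation of the ester enolate gives 4, whose [3,3] shift through a chair joins C1' to the dimethyl-substituted allyl terminus C2' and gives 5, hydrolysed on work-up. C1' is formed racemic, which does not matter because it becomes planar in step 9.

Step 3
Reactants: 6 rac-2,3,3-trimethylpent-4-enoic acid
Product: 7 benzyl rac-2,3,3-trimethylpent-4-enoate
Conditions: BnBr, K2CO3, DMF, rt
Reagents that add atoms: benzyl bromide, BrCc1ccccc1
Why: SN2 O-alkylation of the carboxylate; the hindered benzyl ester withstands steps 4 to 7 and is removed under neutral conditions in step 8.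

Step 4
Reactants: 7 benzyl rac-2,3,3-trimethylpent-4-enoate
Product: 9 benzyl rac-2,3,3-trimethyl-4-oxobutanoate, via ozonide 8 (not isolated)
Conditions: O3, CH2Cl2, −78 °C (indicator dye end point); then Me2S, −78 °C → rt
Reagents that add atoms: ozone, [O-][O+]=O
Why: Ozonolysis of the monosubstituted alkene with reductive work-up of ozonide 8; the benzyl ring reacts far more slowly than the alkene, and the aldehyde formed has no α-hydrogen.

Step 5
Reactants: 9 benzyl rac-2,3,3-trimethyl-4-oxobutanoate; 10 diethyl {2-[methoxy(methyl)amino]-2-oxoethyl}phosphonate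
Product: 11 benzyl (4E)-6-[methoxy(methyl)amino]-2,3,3-trimethyl-6-oxohex-4-enoate (racemic at C2)
Conditions: LiCl, DBU, MeCN, 0 °C → rt
Reagents that add atoms: none
Why: Horner–Wadsworth–Emmons olefination under mild LiCl/amine conditions; the stabilised phosphonate and the bulky quaternary substituent both favour the E alkene.

Step 6
Reactants: 11 benzyl (4E)-6-[methoxy(methyl)amino]-2,3,3-trimethyl-6-oxohex-4-enoate; 12 bis(pinacolato)diboron
Product: 13 benzyl (4R)-6-[methoxy(methyl)amino]-2,3,3-trimethyl-6-oxo-4-(pinacolboryl)hexanoate (both C2 epimers)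
Conditions: CuCl (5 mol%), NaOtBu (10 mol%), (S)-1-[(RP)-2-(diphenylphosphino)ferrocenyl]ethyldicyclohexylphosphine (Josiphos, C36H44FeP2; 5 mol%), MeOH (2 equiv), THF, rt
Reagents that add atoms: none
Why: Copper-catalysed asymmetric conjugate borylation: the ligated copper boryl adds to the E-enamide with boron at the β-carbon C3', and methanol protonates the copper enolate. The chiral bisphosphine selects the alkene face and so sets C3' (4R); the remote racemic C2 centre is expected to have little influence.

Step 7
Reactants: 13 benzyl (4R)-6-[methoxy(methyl)amino]-2,3,3-trimethyl-6-oxo-4-(pinacolboryl)hexanoate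
Product: 14 benzyl (4R)-2,3,3-trimethyl-6-oxo-4-(pinacolboryl)hexanoate (both C2 epimers)
Conditions: Cp2Zr(H)Cl (1.5 equiv), THF, rt, 30 min; aqueous work-up
Reagents that add atoms: none
Why: Hydrozirconation of the amide carbonyl gives a zirconated hemiaminal that releases the aldehyde only on work-up; this reagent reduces tertiary amides much faster than esters, so the benzyl ester and the boronate stay intact.

Step 8
Reactants: 14 benzyl (4R)-2,3,3-trimethyl-6-oxo-4-(pinacolboryl)hexanoate
Product: 15 (4R)-2,3,3-trimethyl-6-oxo-4-(pinacolboryl)hexanoic acid (both C2 epimers)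
Conditions: H2 (1 atm), Pd/C, EtOAc, rt; filtered and used crude
Reagents that add atoms: none
Why: Hydrogenolysis of the benzylic C–O bond frees the acid under neutral conditions, which an aliphatic aldehyde and an alkyl boronate tolerate in a non-alcoholic solvent.

Step 9
Reactants: 15 (4R)-2,3,3-trimethyl-6-oxo-4-(pinacolboryl)hexanoic acid
Product: 18 (1S,3R,5R)-1,2,2-trimethyl-3-(pinacolboryl)-6-oxabicyclo[3.2.0]heptan-7-one, via acyloxypyridinium salt 16 (not isolated), via ammonium enolate 17 (not isolated)
Conditions: 2-chloro-1-methylpyridinium iodide (2 equiv), iPr2NEt (4 equiv), (2S)-2-phenyl-3,4-dihydro-2H-benzo[4,5]thiazolo[3,2-a]pyrimidine [(S)-HBTM, 20 mol%], CH2Cl2 (0.02 M), slow addition of 15, rt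
Reagents that add atoms: none
Why: The carboxylate displaces chloride from the pyridinium salt to give 16; acyl transfer to the isothiourea and loss of the C1' proton (directly or through the ketene) give ammonium enolate 17, whose C1' carbon adds to the C5' aldehyde, and the resulting alkoxide acylates itself on C1 and releases the catalyst. The closest known reaction type is the nucleophile-catalysed aldol-lactonisation of aldehyde acids and keto acids to bicyclic β-lactones, including bis-cyclisations of α-branched acids that create a quaternary α-carbon. The cyclopentane closes by C1'–C5' bond formation in a 5-(enolexo)-exo-trig mode, helped by the C2' gem-dimethyl group, and the β-lactone closes by O–C1 bond formation in a 4-exo-trig acyl substitution. C1' and C5' are set relative to each other by geometry: only the aldolate with C1 and the C5' oxygen on one face can reach the acyl carbon, and the other returns by retro-aldol. Their configuration relative to C3' is set by the catalyst, whose phenyl group shields one face of the planar enolate, and reinforced by the substrate, which places the boronate pseudo-equatorial on the convex face of the forming bicycle. Because C1' is planar in 17, both C2 epimers of 15 give the same lactone. The step needs enolisation at the hindered C1' to outrun self-condensation of the aldehyde, which high dilution, slow addition and the intramolecular trap should secure, and it needs the matched catalyst enantiomer.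

Step 10
Reactants: 18 (1S,3R,5R)-1,2,2-trimethyl-3-(pinacolboryl)-6-oxabicyclo[3.2.0]heptan-7-one
Product: 19 (1S,3R,5R)-5-hydroxy-N-methoxy-N,1,2,2-tetramethyl-3-(pinacolboryl)cyclopentane-1-carboxamide
Conditions: MeNH(OMe)·HCl, iPrMgCl (2 equiv per amine salt), THF, −20 °C; then 18, −20 → 0 °C; aq. NH4Cl
Reagents that add atoms: N,O-dimethylhydroxylamine hydrochloride, CNOC.Cl
Why: Aminolysis of the strained lactone by the preformed magnesium amide at the acyl carbon (acyl–oxygen cleavage); attack at C5' is blocked by the adjacent quaternary carbon and no stereocentre is touched.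

Step 11
Reactants: 19 (1S,3R,5R)-5-hydroxy-N-methoxy-N,1,2,2-tetramethyl-3-(pinacolboryl)cyclopentane-1-carboxamide; 20 4-bromo-2-methylbut-1-ene
Product: 22 1-[(1S,3R,5R)-5-hydroxy-1,2,2-trimethyl-3-(pinacolboryl)cyclopentyl]-4-methylpent-4-en-1-one, via Grignard reagent 21 (not isolated)
Conditions: 20, Mg, THF, rt → 40 °C; then 19 (4 equiv of 21), THF, 0 °C → rt; aq. NH4Cl
Reagents that add atoms: none
Why: One equivalent of 21 deprotonates the C5' hydroxyl and a further one adds to the N-methoxy-N-methylamide to give a chelated tetrahedral intermediate that cannot collapse before work-up, so the addition stops at the ketone (C1–C2 bond). The hindered neopentyl boronate is expected to resist the Grignard reagent at this temperature.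

Step 12
Reactants: 22 1-[(1S,3R,5R)-5-hydroxy-1,2,2-trimethyl-3-(pinacolboryl)cyclopentyl]-4-methylpent-4-en-1-one; 23 allylmagnesium bromide
Product: 24 (4R)-4-[(1S,3R,5R)-5-hydroxy-1,2,2-trimethyl-3-(pinacolboryl)cyclopentyl]-7-methylocta-1,7-dien-4-ol
Conditions: CH2=CHCH2MgBr (3 equiv), Et2O/CH2Cl2, −78 °C, 15 min; aq. NH4Cl at −78 °C
Reagents that add atoms: none
Why: Chelation-controlled Grignard addition: the C5' magnesium alkoxide and the C1 carbonyl close a six-membered chelate whose cyclopentane-side face is covered by the C2' gem-dimethyl carbon, so the allyl group enters from the face of the C1' methyl group. This makes C1 R once the allyl carbon is C6; the Felkin–Anh arrangement with C2' as the large group exposes the same face.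

Step 13
Reactants: 24 (4R)-4-[(1S,3R,5R)-5-hydroxy-1,2,2-trimethyl-3-(pinacolboryl)cyclopentyl]-7-methylocta-1,7-dien-4-ol
Product: 25 (1R)-1-[(1S,3R,5R)-5-hydroxy-1,2,2-trimethyl-3-(pinacolboryl)cyclopentyl]-4-methylcyclohex-3-en-1-ol
Conditions: second-generation Grubbs catalyst RuCl2(=CHPh)(SIMes)(PCy3) (5 mol%), CH2Cl2 (0.01 M), 40 °C
Reagents that add atoms: none
Why: Ring-closing metathesis of the monosubstituted and the 1,1-disubstituted alkene closes the six-membered ring as the trisubstituted C4=C5 alkene with loss of ethene; free hydroxyls and the boronate are tolerated and no stereocentre is affected.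

Step 14
Reactants: 25 (1R)-1-[(1S,3R,5R)-5-hydroxy-1,2,2-trimethyl-3-(pinacolboryl)cyclopentyl]-4-methylcyclohex-3-en-1-ol
Product: 26 (1R)-4-methyl-1-[(1S,3R,5R)-1,2,2-trimethyl-3-(pinacolboryl)-5-(triethylsilyloxy)cyclopentyl]cyclohex-3-en-1-ol
Conditions: Et3SiCl, imidazole, DMF, 0 °C
Reagents that add atoms: chlorotriethylsilane, CC[Si](Cl)(CC)CC
Why: Selective silylation of the secondary C5' hydroxyl; the tertiary C1 hydroxyl between two fully substituted carbons does not react under these conditions and stays free for step 15.

Step 15
Reactants: 26 (1R)-4-methyl-1-[(1S,3R,5R)-1,2,2-trimethyl-3-(pinacolboryl)-5-(triethylsilyloxy)cyclopentyl]cyclohex-3-en-1-ol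
Product: 27 (1S,2S,4R)-2-bromo-1-methyl-4-[(1S,3R,5R)-1,2,2-trimethyl-3-(pinacolboryl)-5-(triethylsilyloxy)cyclopentyl]-7-oxabicyclo[2.2.1]heptane
Conditions: NBS (1.1 equiv), NaHCO3, CH2Cl2, 0 °C, dark
Reagents that add atoms: N-bromosuccinimide, O=C1CCC(=O)N1Br
Why: Transannular bromoetherification: bromonium formation is reversible on both faces, but only the ion anti to the axial C1 hydroxyl is trapped, by attack of that hydroxyl on the tertiary C4 through a boat (five-membered ring closure, Markovnikov). Anti addition places the C4 oxygen cis to C1–O and the C5 bromine on the opposite face; the unactivated boronate is inert to NBS.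

Step 16
Reactants: 27 (1S,2S,4R)-2-bromo-1-methyl-4-[(1S,3R,5R)-1,2,2-trimethyl-3-(pinacolboryl)-5-(triethylsilyloxy)cyclopentyl]-7-oxabicyclo[2.2.1]heptane
Product: 29 (1S,2S,4R)-2-bromo-4-[(1S,3S,5R)-3-bromo-1,2,2-trimethyl-5-(triethylsilyloxy)cyclopentyl]-1-methyl-7-oxabicyclo[2.2.1]heptane, via lithium boronate complex 28 (not isolated)
Conditions: 3,5-(CF3)2C6H3Br, n-BuLi, THF, −78 °C; then 27, −78 °C, 30 min; then NBS (1.5 equiv), −78 °C → rt; aq. NH4Cl
Reagents that add atoms: N-bromosuccinimide, O=C1CCC(=O)N1Br
Why: Stereospecific bromodeboronation: the electron-poor aryllithium adds to boron to give the nucleophilic complex 28, which is brominated at carbon on the face opposite to boron (SE2 with inversion). The C3' boronate (R, anti to the C5' oxygen) thus becomes the C3' bromide (S, syn); the substrate offers the aryllithium no acidic hydrogen and the bromine source no alkene.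

Step 17
Reactants: 29 (1S,2S,4R)-2-bromo-4-[(1S,3S,5R)-3-bromo-1,2,2-trimethyl-5-(triethylsilyloxy)cyclopentyl]-1-methyl-7-oxabicyclo[2.2.1]heptane
Product: 30 (1R,2S,4S)-4-bromo-2-[(1R,3S,4S)-3-bromo-4-methyl-7-oxabicyclo[2.2.1]heptan-1-yl]-2,3,3-trimethylcyclopentan-1-ol
Conditions: HF·pyridine, pyridine, THF, 0 °C → rt
Reagents that add atoms: none
Why: Buffered fluoride cleavage of the triethylsilyl ether; the bridged ether and both secondary bromides are inert to these conditions.

Step 18
Reactants: 30 (1R,2S,4S)-4-bromo-2-[(1R,3S,4S)-3-bromo-4-methyl-7-oxabicyclo[2.2.1]heptan-1-yl]-2,3,3-trimethylcyclopentan-1-ol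
Product: 31 (1R,3S,4S)-3-bromo-1-[(1S,3S,5R)-3-bromo-5-hydroxy-1,2,2-trimethylcyclopentyl]-4-chloro-4-methylcyclohexan-1-ol
Conditions: TiCl4 (3 equiv), CH2Cl2, −78 → −30 °C; aq. NaHCO3
Reagents that add atoms: titanium tetrachloride, Cl[Ti](Cl)(Cl)Cl
Why: Lewis-acid cleavage of a tertiary ether with chloride transfer: the C5' hydroxyl binds titanium, which chelates the bridging oxygen; the C4–O bond ionises with participation of the antiperiplanar C5 bromine (the reverse of step 15), and chloride returns to C4 from the titanium-bearing face, anti to bromine, so chlorine replaces oxygen with retention. The chelated titanium 1,3-diolate of the C5' and C1 oxygens is the expected sink and holds the C1'–C5' bond gauche to C1–O, out of alignment for fragmentation.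

## Compound list

1 | 3-methylbut-2-en-1-ol | CC(C)=CCO | starting material
2 | propanoyl chloride | CCC(=O)Cl | starting material
3 | 3-methylbut-2-en-1-yl propanoate | CCC(=O)OCC=C(C)C | intermediate
4 | trimethyl{[1-(3-methylbut-2-en-1-yloxy)prop-1-en-1-yl]oxy}silane (silyl ketene acetal) | CC=C(O[Si](C)(C)C)OCC=C(C)C | intermediate (not isolated)
5 | trimethylsilyl rac-2,3,3-trimethylpent-4-enoate | C=CC(C)(C)C(C)C(=O)O[Si](C)(C)C | intermediate (not isolated)
6 | rac-2,3,3-trimethylpent-4-enoic acid | C=CC(C)(C)C(C)C(O)=O | intermediate
7 | benzyl rac-2,3,3-trimethylpent-4-enoate | C=CC(C)(C)C(C)C(=O)OCc1ccccc1 | intermediate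
8 | benzyl 2,3-dimethyl-3-(1,2,4-trioxolan-3-yl)butanoate (ozonide) | O=C(OCc1ccccc1)C(C)C(C)(C)C1OCOO1 | intermediate (not isolated)
9 | benzyl rac-2,3,3-trimethyl-4-oxobutanoate | O=CC(C)(C)C(C)C(=O)OCc1ccccc1 | intermediate
10 | diethyl {2-[methoxy(methyl)amino]-2-oxoethyl}phosphonate | CCOP(=O)(CC(=O)N(C)OC)OCC | starting material
11 | benzyl (4E)-6-[methoxy(methyl)amino]-2,3,3-trimethyl-6-oxohex-4-enoate | CON(C)C(=O)/C=C/C(C)(C)C(C)C(=O)OCc1ccccc1 | intermediate
12 | bis(pinacolato)diboron | CC1(C)OB(OC1(C)C)B1OC(C)(C)C(C)(C)O1 | starting material
13 | benzyl (4R)-6-[methoxy(methyl)amino]-2,3,3-trimethyl-6-oxo-4-(pinacolboryl)hexanoate | O=C(OCc1ccccc1)C(C)C(C)(C)[C@H](B1OC(C)(C)C(C)(C)O1)CC(=O)N(C)OC | intermediate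
14 | benzyl (4R)-2,3,3-trimethyl-6-oxo-4-(pinacolboryl)hexanoate | O=C(OCc1ccccc1)C(C)C(C)(C)[C@H](B1OC(C)(C)C(C)(C)O1)CC=O | intermediate
15 | (4R)-2,3,3-trimethyl-6-oxo-4-(pinacolboryl)hexanoic acid | OC(=O)C(C)C(C)(C)[C@H](B1OC(C)(C)C(C)(C)O1)CC=O | intermediate
16 | 1-methyl-2-{[(4R)-2,3,3-trimethyl-6-oxo-4-(pinacolboryl)hexanoyl]oxy}pyridinium iodide | C[n+]1ccccc1OC(=O)C(C)C(C)(C)[C@H](B1OC(C)(C)C(C)(C)O1)CC=O.[I-] | intermediate (not isolated)
17 | C1' ammonium enolate of the acyl group of 15 bound to (S)-HBTM (zwitterion) | [O-]C(=C(C)C(C)(C)[C@H](B1OC(C)(C)C(C)(C)O1)CC=O)[N+]1=C2Sc3ccccc3N2CC[C@H]1c1ccccc1 | intermediate (not isolated)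
18 | (1S,3R,5R)-1,2,2-trimethyl-3-(pinacolboryl)-6-oxabicyclo[3.2.0]heptan-7-one | CC1(C)[C@H](B2OC(C)(C)C(C)(C)O2)C[C@@H](O3)[C@@]1(C)C3=O | intermediate
19 | (1S,3R,5R)-5-hydroxy-N-methoxy-N,1,2,2-tetramethyl-3-(pinacolboryl)cyclopentane-1-carboxamide | CC1(C)[C@H](B2OC(C)(C)C(C)(C)O2)C[C@@H](O)[C@@]1(C)C(=O)N(C)OC | intermediate
20 | 4-bromo-2-methylbut-1-ene | CC(=C)CCBr | starting material
21 | (3-methylbut-3-en-1-yl)magnesium bromide | CC(=C)CC[Mg]Br | intermediate (not isolated)
22 | 1-[(1S,3R,5R)-5-hydroxy-1,2,2-trimethyl-3-(pinacolboryl)cyclopentyl]-4-methylpent-4-en-1-one | CC1(C)[C@H](B2OC(C)(C)C(C)(C)O2)C[C@@H](O)[C@@]1(C)C(=O)CCC(C)=C | intermediate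
23 | allylmagnesium bromide | C=CC[Mg]Br | starting material
24 | (4R)-4-[(1S,3R,5R)-5-hydroxy-1,2,2-trimethyl-3-(pinacolboryl)cyclopentyl]-7-methylocta-1,7-dien-4-ol | CC1(C)[C@H](B2OC(C)(C)C(C)(C)O2)C[C@@H](O)[C@@]1(C)[C@@](CC=C)(O)CCC(C)=C | intermediate
25 | (1R)-1-[(1S,3R,5R)-5-hydroxy-1,2,2-trimethyl-3-(pinacolboryl)cyclopentyl]-4-methylcyclohex-3-en-1-ol | CC1(C)[C@H](B2OC(C)(C)C(C)(C)O2)C[C@@H](O)[C@@]1(C)[C@@]1(O)CCC(C)=CC1 | intermediate
26 | (1R)-4-methyl-1-[(1S,3R,5R)-1,2,2-trimethyl-3-(pinacolboryl)-5-(triethylsilyloxy)cyclopentyl]cyclohex-3-en-1-ol | CC1(C)[C@H](B2OC(C)(C)C(C)(C)O2)C[C@@H](O[Si](CC)(CC)CC)[C@@]1(C)[C@@]1(O)CCC(C)=CC1 | intermediate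
27 | (1S,2S,4R)-2-bromo-1-methyl-4-[(1S,3R,5R)-1,2,2-trimethyl-3-(pinacolboryl)-5-(triethylsilyloxy)cyclopentyl]-7-oxabicyclo[2.2.1]heptane | CC1(C)[C@H](B2OC(C)(C)C(C)(C)O2)C[C@@H](O[Si](CC)(CC)CC)[C@@]1(C)[C@@]13CC[C@](C)(O3)[C@@H](Br)C1 | intermediate
28 | lithium B-[3,5-bis(trifluoromethyl)phenyl] boronate complex of 27 | [Li+].CC1(C)[C@H]([B-]2(OC(C)(C)C(C)(C)O2)c2cc(cc(c2)C(F)(F)F)C(F)(F)F)C[C@@H](O[Si](CC)(CC)CC)[C@@]1(C)[C@@]13CC[C@](C)(O3)[C@@H](Br)C1 | intermediate (not isolated)
29 | (1S,2S,4R)-2-bromo-4-[(1S,3S,5R)-3-bromo-1,2,2-trimethyl-5-(triethylsilyloxy)cyclopentyl]-1-methyl-7-oxabicyclo[2.2.1]heptane | CC1(C)[C@@H](Br)C[C@@H](O[Si](CC)(CC)CC)[C@@]1(C)[C@@]13CC[C@](C)(O3)[C@@H](Br)C1 | intermediate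
30 | (1R,2S,4S)-4-bromo-2-[(1R,3S,4S)-3-bromo-4-methyl-7-oxabicyclo[2.2.1]heptan-1-yl]-2,3,3-trimethylcyclopentan-1-ol | CC1(C)[C@@H](Br)C[C@@H](O)[C@@]1(C)[C@@]13CC[C@](C)(O3)[C@@H](Br)C1 | intermediate
31 | (1R,3S,4S)-3-bromo-1-[(1S,3S,5R)-3-bromo-5-hydroxy-1,2,2-trimethylcyclopentyl]-4-chloro-4-methylcyclohexan-1-ol | CC1(C)[C@@H](Br)C[C@@H](O)[C@@]1(C)[C@@]1(O)CC[C@](C)(Cl)[C@@H](Br)C1 | target

## Step count and least certain steps

Total step count: 18. Longest linear sequence: 18 steps (1 to 31); the route is linear, with 2, 10, 12, 20 and 23 bought.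

**Step 9 (key step).** The most likely failure is slow enolisation at C1', which is α-branched and flanked by the quaternary C2'. The activated acid would then be consumed by self-condensation of the aldehyde, or the catalyst would not turn over. A second risk is insufficient face selection relative to C3' if catalyst and substrate preferences oppose each other.
Fallback, from 15 back to 18: a catalyst-free intramolecular ketene–aldehyde [2+2] cycloaddition. Acid 15 is converted with 1-chloro-N,N,2-trimethylprop-1-en-1-amine (CH2Cl2, 0 °C) into (4R)-2,3,3-trimethyl-6-oxo-4-(pinacolboryl)hexanoyl chloride F1. Slow addition of F1 to Et3N in toluene at 80 °C forces dehydrochlorination to the free ketene (3R)-4,4,5-trimethyl-6-oxo-3-(pinacolboryl)hex-5-enal F2. F2 is expected to add across the tethered aldehyde to give 18, with the relative configuration left to the substrate (boronate on the convex face).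

**Step 18.** The most likely failure is heterolysis of the C1–O bond in place of C4–O, since the C1 cation carries no β-halogen. Proton loss or a 1,2-shift next to the quaternary C1' would follow. Collapse of the bromonium–alkoxide pair back to the ether or by loss of a proton is the other risk, because the titanium alkoxide may be slow to give up chloride.
Fallback, from 30 back to 31: a two-step acylative cleavage, in which the ring oxygen is captured as an ester and cannot re-close, and the product is never exposed to a strong Lewis acid. Acetyl chloride with catalytic ZnCl2 (CH2Cl2, 0 °C) acetylates the C5' hydroxyl and the bridging oxygen. Chloride opens the C4–O bond of the acyloxonium ion, with the same bromine participation, to give (1R,2S,4S)-2-[(1R,3S,4S)-1-acetoxy-3-bromo-4-chloro-4-methylcyclohexyl]-4-bromo-2,3,3-trimethylcyclopentyl acetate F3. iBu2AlH (CH2Cl2, −78 °C) then removes both acetates without touching the halides and gives 31.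

**Step 16.** The most likely failure is loss of stereospecificity. Backside approach to C3' is on the more crowded face of a neopentyl carbon, so single-electron oxidation of the boronate complex and radical recombination may compete and deliver bromine to the open face. Protodeboronation is the lesser risk.
Fallback, from 27 back to 29: exchange through oxygen. Oxidation with NaBO3·4H2O (THF/H2O, rt) should give, with retention, (1R,3S,4R)-3-[(1S,2S,4R)-2-bromo-1-methyl-7-oxabicyclo[2.2.1]heptan-4-yl]-2,2,3-trimethyl-4-(triethylsilyloxy)cyclopentan-1-ol F4. Appel bromination of F4 with CBr4 and P(n-C8H17)3 (toluene, 70 °C) then displaces the activated oxygen with inversion to give 29.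

**Step 12.** The most likely failure is addition through a non-chelated rotamer of the ketone, because allylmagnesium reagents react very fast; this would mean poor or reversed facial selectivity at C1.
Fallback, from 19 back to 24: the order of the two carbon nucleophiles is reversed, which inverts C1 for any given facial preference because C2 and C6 differ only in the alkene they carry. Amide 19 is treated with CH2=CHCH2MgBr (THF, −78 °C, cold quench) to give 1-[(1S,3R,5R)-5-hydroxy-1,2,2-trimethyl-3-(pinacolboryl)cyclopentyl]but-3-en-1-one F5, handled cold to avoid conjugation of the alkene. The organocerium reagent made from 21 and CeCl3 (THF, −78 °C) is then added to F5 to give 24; the cerium reagent suppresses enolisation.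

**Step 11.** The most likely failure is sluggish addition to an amide carbonyl flanked by two fully substituted carbons. The basic Grignard reagent would then have time to demethoxylate the amide and to attack the boronate ester.
Fallback, from 19 back to 22: the carbon nucleophile is added at the aldehyde oxidation level.
- Silylation of 19 (Et3SiOTf, 2,6-lutidine, CH2Cl2, −78 °C) gives (1S,3R,5R)-N-methoxy-N,1,2,2-tetramethyl-3-(pinacolboryl)-5-(triethylsilyloxy)cyclopentane-1-carboxamide F6.
- Cp2Zr(H)Cl (THF, rt) reduces F6 to (1S,3R,5R)-1,2,2-trimethyl-3-(pinacolboryl)-5-(triethylsilyloxy)cyclopentane-1-carbaldehyde F7.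
- Grignard reagent 21 adds to F7 at −78 °C to give 1-[(1R,3R,5R)-1,2,2-trimethyl-3-(pinacolboryl)-5-(triethylsilyloxy)cyclopentyl]-4-methylpent-4-en-1-ol F8 (both carbinol epimers; the descriptor at C1' changes only through priority).
- Dess–Martin periodinane (CH2Cl2, rt) oxidises F8 to 1-[(1S,3R,5R)-1,2,2-trimethyl-3-(pinacolboryl)-5-(triethylsilyloxy)cyclopentyl]-4-methylpent-4-en-1-one F9.
- HF·pyridine (THF, 0 °C) removes the silyl group of F9 and gives 22.

## Further compounds

F1 | step 9 | (4R)-2,3,3-trimethyl-6-oxo-4-(pinacolboryl)hexanoyl chloride | O=C(Cl)C(C)C(C)(C)[C@H](B1OC(C)(C)C(C)(C)O1)CC=O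
F2 | step 9 | (3R)-4,4,5-trimethyl-6-oxo-3-(pinacolboryl)hex-5-enal (ketene) | O=C=C(C)C(C)(C)[C@H](B1OC(C)(C)C(C)(C)O1)CC=O
F3 | step 18 | (1R,2S,4S)-2-[(1R,3S,4S)-1-acetoxy-3-bromo-4-chloro-4-methylcyclohexyl]-4-bromo-2,3,3-trimethylcyclopentyl acetate | CC1(C)[C@@H](Br)C[C@@H](OC(C)=O)[C@@]1(C)[C@@]1(OC(C)=O)CC[C@](C)(Cl)[C@@H](Br)C1
F4 | step 16 | (1R,3S,4R)-3-[(1S,2S,4R)-2-bromo-1-methyl-7-oxabicyclo[2.2.1]heptan-4-yl]-2,2,3-trimethyl-4-(triethylsilyloxy)cyclopentan-1-ol | CC1(C)[C@H](O)C[C@@H](O[Si](CC)(CC)CC)[C@@]1(C)[C@@]13CC[C@](C)(O3)[C@@H](Br)C1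
F5 | step 12 | 1-[(1S,3R,5R)-5-hydroxy-1,2,2-trimethyl-3-(pinacolboryl)cyclopentyl]but-3-en-1-one | CC1(C)[C@H](B2OC(C)(C)C(C)(C)O2)C[C@@H](O)[C@@]1(C)C(=O)CC=C
F6 | step 11 | (1S,3R,5R)-N-methoxy-N,1,2,2-tetramethyl-3-(pinacolboryl)-5-(triethylsilyloxy)cyclopentane-1-carboxamide | CC1(C)[C@H](B2OC(C)(C)C(C)(C)O2)C[C@@H](O[Si](CC)(CC)CC)[C@@]1(C)C(=O)N(C)OC
F7 | step 11 | (1S,3R,5R)-1,2,2-trimethyl-3-(pinacolboryl)-5-(triethylsilyloxy)cyclopentane-1-carbaldehyde | CC1(C)[C@H](B2OC(C)(C)C(C)(C)O2)C[C@@H](O[Si](CC)(CC)CC)[C@@]1(C)C=O
F8 | step 11 | 1-[(1R,3R,5R)-1,2,2-trimethyl-3-(pinacolboryl)-5-(triethylsilyloxy)cyclopentyl]-4-methylpent-4-en-1-ol (both carbinol epimers) | CC1(C)[C@H](B2OC(C)(C)C(C)(C)O2)C[C@@H](O[Si](CC)(CC)CC)[C@@]1(C)C(O)CCC(C)=C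
F9 | step 11 | 1-[(1S,3R,5R)-1,2,2-trimethyl-3-(pinacolboryl)-5-(triethylsilyloxy)cyclopentyl]-4-methylpent-4-en-1-one | CC1(C)[C@H](B2OC(C)(C)C(C)(C)O2)C[C@@H](O[Si](CC)(CC)CC)[C@@]1(C)C(=O)CCC(C)=C
A1 | alternative 1 | (1R,2S,4S)-4-bromo-2-[(1R,3S,4S)-3-bromo-4-methyl-7-oxabicyclo[2.2.1]heptan-1-yl]-2,3,3-trimethylcyclopentan-1-ol (identical with 30) | CC1(C)[C@@H](Br)C[C@@H](O)[C@@]1(C)[C@@]12CC[C@](C)(O2)[C@@H](Br)C1
A2 | alternative 1 | (1R)-1-[(1S,3S,5R)-3-bromo-5-hydroxy-1,2,2-trimethylcyclopentyl]-4-methylcyclohex-3-en-1-ol | CC1(C)[C@@H](Br)C[C@@H](O)[C@@]1(C)[C@@]1(O)CCC(C)=CC1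
A3 | alternative 1 | (1R,3S)-1,2,2-trimethylcyclopentane-1,3-dicarboxylic acid ((+)-camphoric acid) | CC1(C)[C@@H](C(O)=O)CC[C@@]1(C)C(O)=O
A4 | alternative 2 | bromocyclopentane cis-fused to a six-membered cyclic carbonate, spiro at C1 to cyclohexanone ethylene ketal | CC1(C)[C@@H](Br)C[C@@H](OC(=O)O2)[C@@]1(C)C23CCC4(CC3)OCCO4
A5 | alternative 2 | tert-butyl (3R)-2-(1,4-dioxaspiro[4.5]decan-8-ylidene)-6-methylhept-5-en-3-yl carbonate | CC(C)=CC[C@@H](OC(=O)OC(C)(C)C)C(C)=C1CCC2(CC1)OCCO2
A6 | alternative 3 | spiro cyclic N-(2,2,2-trifluoroethyl)iminocarbonate bridging the C5' and C1 oxygens, with C3' boronate, C4 chloride and C5 bromide | CC1(C)[C@H](B2OC(C)(C)C(C)(C)O2)C[C@@H](OC(=NCC(F)(F)F)O3)[C@@]1(C)[C@@]43CC[C@](C)(Cl)[C@@H](Br)C4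
A7 | alternative 3 | tertiary C1 bromide bearing the C5' N-(2,2,2-trifluoroethyl)carbamate (either C1 epimer) | CC1(C)[C@H](B2OC(C)(C)C(C)(C)O2)C[C@@H](OC(=O)NCC(F)(F)F)[C@@]1(C)C3(Br)CC[C@](C)(Cl)[C@@H](Br)C3
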